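## Retrosynthetic overview

1. Atom names used here: butenolide O1, C2 (lactone C=O), C3 (C‑methyl), C4 (C–O‑stearoyl), C5; exocyclic alkene C5=C1′; stereocentre C2′. The enabling feature is that ring O1–C2–C3=C4–C5 is an enol lactone: O1 is both the enol oxygen of a C5 ketone enolised towards C1′ and the acyl oxygen of C2.
2. Key disconnection (last step): C1′–C2′ and O1–C2 together. Acyclic diazo ketone 25 (C1′ = diazo carbon, C5 = ketone, C2 = cis aryl ester) and (S)‑sec‑alkyldichloroborane 26 give, by a Hooz 1,2‑shift with loss of N2, the E enol borinate, which lactonises to the target.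
3. 25 comes from anhydride 20. Its ring (3‑hydroxy‑4‑methylmaleic anhydride, from propanoic acid and oxalyl chloride) is a temporary template that holds C2 and C5 cis across C3=C4 before it is opened regioselectively.
4. The boron partner 14 comes from dendrolasin (furylmethyl Grignard + geranyl chloride) by SeO2 oxidation, vinyl Stille coupling, hydroboration and lithiation–borylation, which sets C2′ (S).
5. Ring order: the furan is bought; the anhydride ring is formed in step 10 and opened in step 12; the butenolide ring is closed last, in step 15.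

Key step: step 15

Remark on the structure: the SMILES places the side chain on C1′ trans to the ring oxygen (5E, i.e. cis to C4) and gives S at C2′; the route is built for exactly this isomer, which is the more crowded alkene geometry and therefore has to be made under kinetic control.

## Route

Step 1
Reactants: 1 furan-3-ylmethanol
Product: 2 3-(chloromethyl)furan
Conditions: SOCl2, pyridine, Et2O, 0 °C; used at once
Reagents that add atoms: thionyl chloride, O=S(Cl)Cl
Why: Chlorodehydroxylation of a primary furylmethyl alcohol via its chlorosulfite, with pyridine buffering the acid-sensitive furan.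

Step 2
Reactants: 2 3-(chloromethyl)furan; 3 geranyl chloride
Product: 5 dendrolasin, via furan-3-ylmethylmagnesium chloride 4 (not isolated)
Conditions: Mg, THF, 0 °C; then 3, Li2CuCl4 (3 mol%), THF, 0 °C
Reagents that add atoms: none
Why: Copper-catalysed Grignard–allyl halide cross-coupling in the SN2 sense; the fully substituted gamma carbon of geranyl chloride disfavours SN2′ attack, so the E alkene is kept.

Step 3
Reactants: 5 dendrolasin
Product: 6 neotorreyol
Conditions: SeO2 (cat.), t-BuOOH, salicylic acid (cat.), CH2Cl2, 0 °C to rt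
Reagents that add atoms: tert-butyl hydroperoxide, CC(C)(C)OO
Why: Riley-type SeO2 allylic oxidation (ene reaction, then [2,3]-sigmatropic shift) should attack the most electron-rich terminal trisubstituted alkene at the methyl group trans to the chain, giving the E allylic alcohol.

Step 4
Reactants: 6 neotorreyol
Product: 7 3-[(3E,7E)-9-bromo-4,8-dimethylnona-3,7-dien-1-yl]furan
Conditions: CBr4, PPh3, CH2Cl2, 0 °C
Reagents that add atoms: carbon tetrabromide, BrC(Br)(Br)Br
Why: Appel bromination, an SN2 displacement at the primary allylic carbon that leaves the alkene geometry untouched.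

Step 5
Reactants: 7 3-[(3E,7E)-9-bromo-4,8-dimethylnona-3,7-dien-1-yl]furan
Product: 8 3-[(3E,7E)-4,8-dimethylundeca-3,7,10-trien-1-yl]furan
Conditions: Bu3SnCH=CH2, Pd2(dba)3 (2.5 mol%), tri(2-furyl)phosphine, THF, 50 °C
Reagents that add atoms: tributyl(vinyl)stannane, C=C[Sn](CCCC)(CCCC)CCCC
Why: Stille coupling of an allylic bromide through a pi-allylpalladium intermediate, which should couple at the unsubstituted allyl terminus to give the skipped diene with the E alkene retained.

Step 6
Reactants: 8 3-[(3E,7E)-4,8-dimethylundeca-3,7,10-trien-1-yl]furan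
Product: 9 2-[(4E,8E)-11-(furan-3-yl)-4,8-dimethylundeca-4,8-dien-1-yl]-4,4,5,5-tetramethyl-1,3,2-dioxaborolane
Conditions: pinacolborane, [Ir(cod)Cl]2 (1.5 mol%), dppm, CH2Cl2, rt
Reagents that add atoms: pinacolborane, CC1(C)OBOC1(C)C
Why: Iridium-catalysed anti-Markovnikov hydroboration is selective for the monosubstituted alkene over the two trisubstituted alkenes and the furan.

Step 7
Reactants: 9 2-[(4E,8E)-11-(furan-3-yl)-4,8-dimethylundeca-4,8-dien-1-yl]-4,4,5,5-tetramethyl-1,3,2-dioxaborolane; 10 ethyl N,N-diisopropylcarbamate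
Product: 13 2-[(2S,6E,10E)-13-(furan-3-yl)-6,10-dimethyltrideca-6,10-dien-2-yl]-4,4,5,5-tetramethyl-1,3,2-dioxaborolane, via lithiated carbamate 11 (not isolated), via boronate complex 12 (not isolated)
Conditions: 10, s-BuLi, (+)-sparteine, Et2O, −78 °C, 5 h; then 9, −78 °C, 1 h; then MgBr2·OEt2, Et2O, reflux, 12 h
Reagents that add atoms: none
Why: Lithiation–borylation: sparteine-mediated enantioselective deprotonation gives the configurationally stable (R)-lithio carbamate, which is borylated with retention and then undergoes a stereospecific 1,2-metallate rearrangement anti to the carbamate (inversion), so reagent control by (+)-sparteine sets the S centre.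

Step 8
Reactants: 13 2-[(2S,6E,10E)-13-(furan-3-yl)-6,10-dimethyltrideca-6,10-dien-2-yl]-4,4,5,5-tetramethyl-1,3,2-dioxaborolane
Product: 14 potassium trifluoro[(2S,6E,10E)-13-(furan-3-yl)-6,10-dimethyltrideca-6,10-dien-2-yl]borate
Conditions: KHF2, MeOH/H2O, rt
Reagents that add atoms: potassium hydrogen difluoride, F.[F-].[K+]
Why: Ligand exchange at boron to the storable trifluoroborate; no bond to the stereocentre is broken.

Step 9
Reactants: 15 propanoic acid
Product: 16 1,1-bis(trimethylsilyloxy)prop-1-ene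
Conditions: LiN(i-Pr)2 (2.2 equiv), THF, −78 to 0 °C; then Me3SiCl, −78 °C to rt
Reagents that add atoms: chlorotrimethylsilane, C[Si](C)(C)Cl
Why: Double deprotonation to the enediolate and O,O-bis-silylation gives the bis-silyl ketene acetal.

Step 10
Reactants: 16 1,1-bis(trimethylsilyloxy)prop-1-ene; 17 oxalyl chloride
Product: 18 3-hydroxy-4-methylfuran-2,5-dione
Conditions: Me3SiOTf (cat.), CH2Cl2, −78 °C to rt
Reagents that add atoms: none
Why: C-acylation of the ketene acetal by oxalyl chloride and ring closure of the silyl ester onto the second acid chloride (cyclocondensation) gives the hydroxymaleic anhydride, whose ring fixes the two carbonyl carbons cis on the C=C bond.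

Step 11
Reactants: 18 3-hydroxy-4-methylfuran-2,5-dione; 19 octadecanoyl chloride
Product: 20 4-methyl-2,5-dioxo-2,5-dihydrofuran-3-yl octadecanoate
Conditions: 2,6-lutidine, CH2Cl2, 0 °C
Reagents that add atoms: none
Why: O-acylation of an acidic enol (vinylogous acid) by an acid chloride with a non-nucleophilic base.

Step 12
Reactants: 20 4-methyl-2,5-dioxo-2,5-dihydrofuran-3-yl octadecanoate
Product: 22 4-[(4-methoxyphenyl)methyl] 1-(4-nitrophenyl) (2E)-2-methyl-3-(octadecanoyloxy)but-2-enedioate, via half ester 21 (not isolated)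
Conditions: 4-methoxybenzyl alcohol (1.0 equiv), CH2Cl2, 0 °C to rt; then 4-nitrophenol, DCC, 0 °C to rt
Reagents that add atoms: 4-methoxybenzyl alcohol, COc1ccc(CO)cc1; 4-nitrophenol, Oc1ccc(cc1)[N+](=O)[O-]
Why: Anhydride alcoholysis should occur at the carbonyl attached to the acyloxy-bearing carbon (inductively activated, while the other carbonyl is deactivated as a vinylogous carbonate), followed by carbodiimide esterification of the freed acid; the cis arrangement of the two carbonyls is inherited from the ring.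

Step 13
Reactants: 22 4-[(4-methoxyphenyl)methyl] 1-(4-nitrophenyl) (2E)-2-methyl-3-(octadecanoyloxy)but-2-enedioate
Product: 23 (2E)-3-methyl-4-(4-nitrophenoxy)-2-(octadecanoyloxy)-4-oxobut-2-enoic acid
Conditions: CF3CO2H, Et3SiH, CH2Cl2, 0 °C; used without delay
Reagents that add atoms: none
Why: Acidolysis of the 4-methoxybenzyl ester with silane trapping of the benzylic cation; under acid the carboxyl stays protonated and should not close onto the neighbouring aryl ester, and the aryl and enol esters are acid-stable.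

Step 14
Reactants: 23 (2E)-3-methyl-4-(4-nitrophenoxy)-2-(octadecanoyloxy)-4-oxobut-2-enoic acid
Product: 25 4-nitrophenyl (2E)-5-diazo-2-methyl-3-(octadecanoyloxy)-4-oxopent-2-enoate, via acid chloride 24 (not isolated)
Conditions: (COCl)2, DMF (cat.), CH2Cl2, 0 °C to rt, evaporate; then CH2N2 (2.5 equiv), Et2O, 0 °C
Reagents that add atoms: diazomethane, C=[N+]=[N-]
Why: Acylation of diazomethane by the acid chloride (first stage of the Arndt–Eistert sequence), the second equivalent of diazomethane taking up HCl.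

Step 15
Reactants: 14 potassium trifluoro[(2S,6E,10E)-13-(furan-3-yl)-6,10-dimethyltrideca-6,10-dien-2-yl]borate; 25 4-nitrophenyl (2E)-5-diazo-2-methyl-3-(octadecanoyloxy)-4-oxopent-2-enoate
Product: 29 (5E)-5-[(2S,6E,10E)-13-(furan-3-yl)-2,6,10-trimethyltrideca-6,10-dien-1-ylidene]-3-methyl-2-oxo-2,5-dihydrofuran-4-yl octadecanoate, via alkyldichloroborane 26 (not isolated), via diazonium borate 27 (not isolated), via enol borinate 28 (not isolated)
Conditions: 14, SiCl4 (1.0 equiv), CH2Cl2/MeCN, 0 °C to rt, 1 h; then 25, 2,6-di-tert-butylpyridine (0.2 equiv), CH2Cl2, −78 to −20 °C; then rt, 2 h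
Reagents that add atoms: none
Why: Proposed new method: the diazo carbon of 25 adds to the Lewis-acidic boron of 26, the sec-alkyl group migrates from boron to carbon as N2 leaves, boron shifts from carbon to the ketone oxygen, and the O-boron enolate then acylates itself on the cis aryl ester; the closest known reaction is the Hooz alkylation of alpha-diazo ketones with alkyldichloroboranes, whose enol borinates have been trapped by protons, silyl groups or aldehydes but not by an internal ester. The butenolide ring closes by 5-exo-trig attack of the enol oxygen on the aryl ester carbonyl, 4-nitrophenoxide leaving to boron. No new stereocentre is created: the S centre from step 7 is carried over because the 1,2-shift proceeds with retention at the migrating carbon. The step needs the E enolate (chain trans to oxygen), which is the kinetic geometry of Hooz enolates because the diazo ketone reacts in its s-cis form and the alkyl group enters anti to the departing N2; ring closure at low temperature should lock this geometry before any E to Z equilibration. Alkyl rather than chloride migration is favoured by the low temperature, and the furan and the trisubstituted alkenes should survive because the borane is made without protic acid, in the presence of a hindered base, and is consumed at −78 °C.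

## Compound list

1 | furan-3-ylmethanol | OCc1ccoc1 | starting material
2 | 3-(chloromethyl)furan | ClCc1ccoc1 | intermediate
3 | geranyl chloride, (2E)-1-chloro-3,7-dimethylocta-2,6-diene | CC(C)=CCC/C(C)=C/CCl | starting material
4 | (furan-3-ylmethyl)magnesium chloride | Cl[Mg]Cc1ccoc1 | intermediate
5 | dendrolasin, 3-[(3E)-4,8-dimethylnona-3,7-dien-1-yl]furan | CC(C)=CCC/C(C)=C/CCc1ccoc1 | intermediate
6 | neotorreyol, (2E,6E)-9-(furan-3-yl)-2,6-dimethylnona-2,6-dien-1-ol | OC/C(C)=C/CC/C(C)=C/CCc1ccoc1 | intermediate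
7 | 3-[(3E,7E)-9-bromo-4,8-dimethylnona-3,7-dien-1-yl]furan | BrC/C(C)=C/CC/C(C)=C/CCc1ccoc1 | intermediate
8 | 3-[(3E,7E)-4,8-dimethylundeca-3,7,10-trien-1-yl]furan | C=CC/C(C)=C/CC/C(C)=C/CCc1ccoc1 | intermediate
9 | 2-[(4E,8E)-11-(furan-3-yl)-4,8-dimethylundeca-4,8-dien-1-yl]-4,4,5,5-tetramethyl-1,3,2-dioxaborolane | CC1(C)OB(CCC/C(C)=C/CC/C(C)=C/CCc2ccoc2)OC1(C)C | intermediate
10 | ethyl N,N-diisopropylcarbamate | CCOC(=O)N(C(C)C)C(C)C | starting material
11 | (1R)-1-lithioethyl N,N-diisopropylcarbamate, (+)-sparteine complex | [Li][C@H](C)OC(=O)N(C(C)C)C(C)C | intermediate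
12 | lithium {(1R)-1-[(diisopropylcarbamoyl)oxy]ethyl}[(4E,8E)-11-(furan-3-yl)-4,8-dimethylundeca-4,8-dien-1-yl](pinacolato)borate | C[C@H](OC(=O)N(C(C)C)C(C)C)[B-]1(CCC/C(C)=C/CC/C(C)=C/CCc2ccoc2)OC(C)(C)C(C)(C)O1.[Li+] | intermediate
13 | 2-[(2S,6E,10E)-13-(furan-3-yl)-6,10-dimethyltrideca-6,10-dien-2-yl]-4,4,5,5-tetramethyl-1,3,2-dioxaborolane | C[C@H](B1OC(C)(C)C(C)(C)O1)CCC/C(C)=C/CC/C(C)=C/CCc1ccoc1 | intermediate
14 | potassium trifluoro[(2S,6E,10E)-13-(furan-3-yl)-6,10-dimethyltrideca-6,10-dien-2-yl]borate | C[C@H]([B-](F)(F)F)CCC/C(C)=C/CC/C(C)=C/CCc1ccoc1.[K+] | intermediate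
15 | propanoic acid | CCC(=O)O | starting material
16 | 1,1-bis(trimethylsilyloxy)prop-1-ene | CC=C(O[Si](C)(C)C)O[Si](C)(C)C | intermediate
17 | oxalyl chloride | ClC(=O)C(Cl)=O | starting material
18 | 3-hydroxy-4-methylfuran-2,5-dione | CC1=C(O)C(=O)OC1=O | intermediate
19 | octadecanoyl chloride (stearoyl chloride) | CCCCCCCCCCCCCCCCCC(Cl)=O | starting material
20 | 4-methyl-2,5-dioxo-2,5-dihydrofuran-3-yl octadecanoate | CCCCCCCCCCCCCCCCCC(=O)OC1=C(C)C(=O)OC1=O | intermediate
21 | (2E)-4-[(4-methoxyphenyl)methoxy]-2-methyl-3-(octadecanoyloxy)-4-oxobut-2-enoic acid (both carbonyl carbons cis) | COc1ccc(COC(=O)/C(OC(=O)CCCCCCCCCCCCCCCCC)=C(/C)C(=O)O)cc1 | intermediate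
22 | 4-[(4-methoxyphenyl)methyl] 1-(4-nitrophenyl) (2E)-2-methyl-3-(octadecanoyloxy)but-2-enedioate | COc1ccc(COC(=O)/C(OC(=O)CCCCCCCCCCCCCCCCC)=C(/C)C(=O)Oc2ccc(cc2)[N+](=O)[O-])cc1 | intermediate
23 | (2E)-3-methyl-4-(4-nitrophenoxy)-2-(octadecanoyloxy)-4-oxobut-2-enoic acid | OC(=O)/C(OC(=O)CCCCCCCCCCCCCCCCC)=C(/C)C(=O)Oc1ccc(cc1)[N+](=O)[O-] | intermediate
24 | 4-nitrophenyl (2E)-4-chloro-2-methyl-3-(octadecanoyloxy)-4-oxobut-2-enoate | ClC(=O)/C(OC(=O)CCCCCCCCCCCCCCCCC)=C(/C)C(=O)Oc1ccc(cc1)[N+](=O)[O-] | intermediate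
25 | 4-nitrophenyl (2E)-5-diazo-2-methyl-3-(octadecanoyloxy)-4-oxopent-2-enoate (ketone and ester carbons cis) | [N-]=[N+]=CC(=O)/C(OC(=O)CCCCCCCCCCCCCCCCC)=C(/C)C(=O)Oc1ccc(cc1)[N+](=O)[O-] | intermediate
26 | dichloro[(2S,6E,10E)-13-(furan-3-yl)-6,10-dimethyltrideca-6,10-dien-2-yl]borane | C[C@H](B(Cl)Cl)CCC/C(C)=C/CC/C(C)=C/CCc1ccoc1 | intermediate
27 | zwitterionic diazonium borate from addition of the diazo carbon of 25 to the boron of 26 | C[C@H]([B-](Cl)(Cl)C([N+]#N)C(=O)/C(OC(=O)CCCCCCCCCCCCCCCCC)=C(/C)C(=O)Oc1ccc(cc1)[N+](=O)[O-])CCC/C(C)=C/CC/C(C)=C/CCc1ccoc1 | intermediate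
28 | (E)-O-dichloroboryl enolate (chain trans to the enol oxygen), still bearing the cis 4-nitrophenyl ester | ClB(Cl)O/C(=C/[C@@H](C)CCC/C(C)=C/CC/C(C)=C/CCc1ccoc1)/C(OC(=O)CCCCCCCCCCCCCCCCC)=C(/C)C(=O)Oc1ccc(cc1)[N+](=O)[O-] | intermediate
29 | (5E)-5-[(2S,6E,10E)-13-(furan-3-yl)-2,6,10-trimethyltrideca-6,10-dien-1-ylidene]-3-methyl-2-oxo-2,5-dihydrofuran-4-yl octadecanoate | CCCCCCCCCCCCCCCCCC(=O)OC1=C(C)C(=O)O/C1=C/[C@@H](C)CCC/C(C)=C/CC/C(C)=C/CCc1ccoc1 | target

## Step count and risks

Total step count: 15. Longest linear sequence: 9 steps (steps 1–8, then step 15); the second branch is steps 9–14.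

**Step 15 (proposed new method).** What may go wrong: chloride instead of alkyl migration at boron; E to Z equilibration or C-protonation of the boron enolate before the ring closes; Lewis-acid-induced cyclisation of the furan–diene chain. The fallback forms the same bond by a stereoretentive Negishi coupling of known type; it sets out from 9 and 20 and comes back at 29.
- From 9, the sequence of step 7 run with (−)-sparteine would pass through the (1S)-lithiated carbamate F1 and the enantiomeric boronate complex F2 to the (2R)-boronic ester F3.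
- Oxidation (NaBO3·4H2O, THF/H2O, retention) would give the (2R)-alcohol F4, and Appel iodination (I2, PPh3, imidazole, inversion) the (12S)-iodide F5.
- Iodine–lithium exchange (t-BuLi, pentane/Et2O, −100 °C, retention) would give the sec-alkyllithium F6, trapped at once with Me3SiCH2ZnBr·LiBr as the configurationally stable mixed dialkylzinc F7.
- From 20, Ramirez dibromo-olefination (CBr4, PPh3) at the more electrophilic anhydride carbonyl would give the dibromomethylidene butenolide F8.
- Hydrodebromination with Bu3SnH and Pd(PPh3)4 should remove the bromine trans to the larger ring carbon (the one cis to the ring oxygen), giving the (E)-bromomethylidene butenolide F9.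
- Coupling of F7 with F9 (Pd(P(t-Bu)3)2, THF, −25 °C), retentive at both carbons, would give 29.

**Step 12.** What may go wrong: attack of the alcohol at the other anhydride carbonyl, or acyl transfer from the enol stearate. The fallback fixes the regiochemistry by a ring instead of by a selective attack; it sets out from 19 and comes back at 23.
- Commercially available 3-methyltetronic acid would be O-acylated with 19 (Et3N, CH2Cl2) to the tetronate stearate F10, in which the lactone carbonyl is by constitution the carbon next to C-methyl.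
- Silylation (t-BuMe2SiOTf, Et3N) would give the silyloxyfuran F11.
- Photooxygenation (O2, rose bengal, light, −78 °C) would give the hydroxybutenolide F12, the ring tautomer of the Z aldehyde acid.
- Carbodiimide esterification with 4-nitrophenol would trap the open form as the formyl ester F13.
- Pinnick oxidation (NaClO2, NaH2PO4, 2-methylbut-2-ene) would give 23, from which steps 14 and 15 follow.

**Step 3.** What may go wrong: oxidation of the furan ring, over-oxidation to the enal, or attack at the internal alkene. The fallback installs the oxygen before the furan is attached; it sets out from 4 and comes back at 6.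
- Geranyl acetate, a routine substrate for the same SeO2/t-BuOOH oxidation, would give 8-hydroxygeranyl acetate F14.
- Silylation (t-BuMe2SiCl, imidazole) would give the silyl ether acetate F15, and methanolysis (K2CO3, MeOH) the allylic alcohol F16.
- MsCl, LiCl and 2,4,6-collidine in DMF would give the allylic chloride F17.
- Coupling with Grignard reagent 4 (Li2CuCl4, THF, 0 °C) would give the silyl ether F18, and Bu4NF would release 6.

## Further compounds

F1 | step 15 | (1S)-1-lithioethyl N,N-diisopropylcarbamate, (−)-sparteine complex | [Li][C@@H](C)OC(=O)N(C(C)C)C(C)C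
F2 | step 15 | lithium {(1S)-1-[(diisopropylcarbamoyl)oxy]ethyl}[(4E,8E)-11-(furan-3-yl)-4,8-dimethylundeca-4,8-dien-1-yl](pinacolato)borate | C[C@@H](OC(=O)N(C(C)C)C(C)C)[B-]1(CCC/C(C)=C/CC/C(C)=C/CCc2ccoc2)OC(C)(C)C(C)(C)O1.[Li+]
F3 | step 15 | 2-[(2R,6E,10E)-13-(furan-3-yl)-6,10-dimethyltrideca-6,10-dien-2-yl]-4,4,5,5-tetramethyl-1,3,2-dioxaborolane | C[C@@H](B1OC(C)(C)C(C)(C)O1)CCC/C(C)=C/CC/C(C)=C/CCc1ccoc1
F4 | step 15 | (2R,6E,10E)-13-(furan-3-yl)-6,10-dimethyltrideca-6,10-dien-2-ol | C[C@@H](O)CCC/C(C)=C/CC/C(C)=C/CCc1ccoc1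
F5 | step 15 | 3-[(3E,7E,12S)-12-iodo-4,8-dimethyltrideca-3,7-dien-1-yl]furan | C[C@H](I)CCC/C(C)=C/CC/C(C)=C/CCc1ccoc1
F6 | step 15 | [(2S,6E,10E)-13-(furan-3-yl)-6,10-dimethyltrideca-6,10-dien-2-yl]lithium | C[C@H]([Li])CCC/C(C)=C/CC/C(C)=C/CCc1ccoc1
F7 | step 15 | [(2S,6E,10E)-13-(furan-3-yl)-6,10-dimethyltrideca-6,10-dien-2-yl][(trimethylsilyl)methyl]zinc | C[C@H]([Zn]C[Si](C)(C)C)CCC/C(C)=C/CC/C(C)=C/CCc1ccoc1
F8 | step 15 | 5-(dibromomethylidene)-3-methyl-2-oxo-2,5-dihydrofuran-4-yl octadecanoate | CCCCCCCCCCCCCCCCCC(=O)OC1=C(C)C(=O)OC1=C(Br)Br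
F9 | step 15 | (5E)-5-(bromomethylidene)-3-methyl-2-oxo-2,5-dihydrofuran-4-yl octadecanoate | CCCCCCCCCCCCCCCCCC(=O)OC1=C(C)C(=O)O/C1=C/Br
F10 | step 12 | 3-methyl-2-oxo-2,5-dihydrofuran-4-yl octadecanoate | CCCCCCCCCCCCCCCCCC(=O)OC1=C(C)C(=O)OC1
F11 | step 12 | 5-{[tert-butyl(dimethyl)silyl]oxy}-4-methylfuran-3-yl octadecanoate | CCCCCCCCCCCCCCCCCC(=O)Oc1coc(O[Si](C)(C)C(C)(C)C)c1C
F12 | step 12 | 5-hydroxy-3-methyl-2-oxo-2,5-dihydrofuran-4-yl octadecanoate | CCCCCCCCCCCCCCCCCC(=O)OC1=C(C)C(=O)OC1O
F13 | step 12 | 4-nitrophenyl (2E)-2-methyl-3-(octadecanoyloxy)-4-oxobut-2-enoate | O=C/C(OC(=O)CCCCCCCCCCCCCCCCC)=C(/C)C(=O)Oc1ccc(cc1)[N+](=O)[O-]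
F14 | step 3 | (2E,6E)-8-hydroxy-3,7-dimethylocta-2,6-dien-1-yl acetate | CC(=O)OC/C=C(C)/CC/C=C(C)/CO
F15 | step 3 | (2E,6E)-8-{[tert-butyl(dimethyl)silyl]oxy}-3,7-dimethylocta-2,6-dien-1-yl acetate | CC(=O)OC/C=C(C)/CC/C=C(C)/CO[Si](C)(C)C(C)(C)C
F16 | step 3 | (2E,6E)-8-{[tert-butyl(dimethyl)silyl]oxy}-3,7-dimethylocta-2,6-dien-1-ol | OC/C=C(C)/CC/C=C(C)/CO[Si](C)(C)C(C)(C)C
F17 | step 3 | tert-butyl{[(2E,6E)-8-chloro-2,6-dimethylocta-2,6-dien-1-yl]oxy}dimethylsilane | ClC/C=C(C)/CC/C=C(C)/CO[Si](C)(C)C(C)(C)C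
F18 | step 3 | tert-butyl{[(2E,6E)-9-(furan-3-yl)-2,6-dimethylnona-2,6-dien-1-yl]oxy}dimethylsilane | CC(C)(C)[Si](C)(C)OC/C(C)=C/CC/C(C)=C/CCc1ccoc1
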